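**Retrosynthetic overview**
1. Target 26 ⇐ (R)-acylal acetate 25 by lipase alcoholysis ⇐ racemic lactol 24 by lipase-catalysed dynamic kinetic resolution, which sets the only stereocentre at the very end.
2. Hydroxyphthalide (γ-lactol) ring of 24 ⇐ depsidone 22 carrying a dioxolane-masked aldehyde next to a methyl ester (acid unmasking and lactolisation).
3. Seven-membered depsidone lactone of 22 ⇐ 2-aryloxybenzoic acid 21 (carbodiimide lactonisation) ⇐ benzyl-protected 20.
4. Diaryl ether 20 ⇐ Ullmann coupling of bromo acid 8 (six steps from creosol) with phenol 19 (six steps from methyl 2,4-dihydroxy-3-methylbenzoate).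
5. Ring order: both benzene rings are bought; the dioxepinone ring is closed in step 15, the lactol ring in step 16.

Assumption: the lactol carbon is treated as an isolable stereocentre although it can epimerise by ring–chain tautomerism in basic or protic media, and the named lipase is taken to be R-selective for this hemiacetal (to be confirmed on the racemate).

**Route**

Step 1
Reactants: 1 creosol (2-methoxy-4-methylphenol)
Product: 2 creosol acetate (2-methoxy-4-methylphenyl acetate)
Conditions: Ac2O, pyridine, DMAP (cat.), CH2Cl2, rt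
Reagents that add atoms: acetic anhydride CC(=O)OC(C)=O
Why: O-acetylation tames the phenol oxygen so that the methoxy group controls the next electrophilic substitution.

Step 2
Reactants: 2 creosol acetate
Product: 4 formyl acetate (5-formyl-2-methoxy-4-methylphenyl acetate), via chloro ether 3 (not isolated)
Conditions: Cl2CHOMe, TiCl4, CH2Cl2, −10 → 0 °C; then ice-cold 1 M HCl
Reagents that add atoms: dichloromethyl methyl ether COC(Cl)Cl; water O
Why: Rieche formylation goes para to OMe and ortho to CH3, the most activated free position, and the α-chloro ether hydrolyses on work-up.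

Step 3
Reactants: 4 formyl acetate
Product: 5 phenol aldehyde (5-hydroxy-4-methoxy-2-methylbenzaldehyde)
Conditions: K2CO3 (0.2 eq), MeOH, rt
Reagents that add atoms: none
Why: Mild transesterification (Zemplén-type methanolysis) frees the phenol without touching the aldehyde.

Step 4
Reactants: 5 phenol aldehyde
Product: 6 bromophenol aldehyde (2-bromo-3-hydroxy-4-methoxy-6-methylbenzaldehyde)
Conditions: Br2 (1.05 eq), NaOAc, AcOH, 15 °C
Reagents that add atoms: bromine BrBr
Why: Electrophilic aromatic bromination goes to the only free position ortho to the free OH (para is blocked), as in the isovanillin to 2-bromoisovanillin case.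

Step 5
Reactants: 6 bromophenol aldehyde
Product: 7 MOM bromo aldehyde (2-bromo-4-methoxy-3-(methoxymethoxy)-6-methylbenzaldehyde)
Conditions: MOMCl, iPr2NEt, CH2Cl2, 0 °C → rt
Reagents that add atoms: chloromethyl methyl ether COCCl
Why: Williamson-type O-alkylation gives a MOM ether that survives base, copper, hydrogenolysis and carbodiimide and falls off in the final acid step.

Step 6
Reactants: 7 MOM bromo aldehyde
Product: 8 bromo acid (2-bromo-4-methoxy-3-(methoxymethoxy)-6-methylbenzoic acid)
Conditions: NaClO2, NaH2PO4, 2-methyl-2-butene, t-BuOH/H2O, rt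
Reagents that add atoms: sodium chlorite [Na+].[O-]Cl=O
Why: Pinnick oxidation converts hindered aryl aldehydes to acids at pH about 4, where the MOM ether is stable.

Step 7
Reactants: 9 methyl 2,4-dihydroxy-3-methylbenzoate
Product: 11 methyl 5-formyl-2,4-dihydroxy-3-methylbenzoate, via chloro ether 10 (not isolated)
Conditions: Cl2CHOMe, TiCl4, CH2Cl2, 0 °C → rt; then 1 M HCl
Reagents that add atoms: dichloromethyl methyl ether COC(Cl)Cl; water O
Why: Rieche formylation attacks C5 (ortho to 4-OH, para to 2-OH); C6 is meta to both hydroxyls and stays untouched.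

Step 8
Reactants: 11 methyl 5-formyl-2,4-dihydroxy-3-methylbenzoate
Product: 12 methyl 2,4-bis(benzyloxy)-5-formyl-3-methylbenzoate
Conditions: BnBr (2.6 eq), K2CO3, DMF, 60 °C
Reagents that add atoms: benzyl bromide BrCc1ccccc1
Why: Williamson etherification at 60 °C alkylates both chelated phenols.

Step 9
Reactants: 12 methyl 2,4-bis(benzyloxy)-5-formyl-3-methylbenzoate
Product: 14 methyl 2,4-bis(benzyloxy)-5-hydroxy-3-methylbenzoate, via aryl formate 13 (not isolated)
Conditions: mCPBA, CH2Cl2, rt; NaHCO3 wash; then K2CO3 (0.2 eq), MeOH, 0 °C → rt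
Reagents that add atoms: 3-chloroperbenzoic acid O=C(OO)c1cccc(Cl)c1
Why: Baeyer–Villiger (Dakin-type) oxidation; the aryl group with ortho and para alkoxy donors migrates, and the formate is cleaved by methanolysis while the hindered methyl ester survives.

Step 10
Reactants: 14 methyl 2,4-bis(benzyloxy)-5-hydroxy-3-methylbenzoate
Product: 15 methyl 2,4-bis(benzyloxy)-5-(methoxymethoxy)-3-methylbenzoate
Conditions: MOMCl, iPr2NEt, CH2Cl2, 0 °C → rt
Reagents that add atoms: chloromethyl methyl ether COCCl
Why: The MOM ether protects the phenol and acts as a second directing group for the metalation.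

Step 11
Reactants: 15 methyl 2,4-bis(benzyloxy)-5-(methoxymethoxy)-3-methylbenzoate
Product: 17 methyl 4,6-bis(benzyloxy)-2-formyl-3-(methoxymethoxy)-5-methylbenzoate, via arylmagnesium chloride 16 (not isolated)
Conditions: TMPMgCl·LiCl (1.5 eq), THF, 0 °C, 2 h; then DMF, 0 °C → rt; aq. NH4Cl
Reagents that add atoms: N,N-dimethylformamide CN(C)C=O
Why: Directed ortho-magnesiation with the Knochel–Hauser base removes the only ring hydrogen, flanked by ester and OMOM, and the ester-tolerant aryl-Mg is formylated by DMF.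

Step 12
Reactants: 17 methyl 4,6-bis(benzyloxy)-2-formyl-3-(methoxymethoxy)-5-methylbenzoate
Product: 19 methyl 4,6-bis(benzyloxy)-2-(1,3-dioxolan-2-yl)-3-hydroxy-5-methylbenzoate, via MOM dioxolane 18 (not isolated)
Conditions: HOCH2CH2OH (10 eq), TsOH·H2O (0.1 eq), toluene, reflux, Dean–Stark; NaHCO3 quench
Reagents that add atoms: ethylene glycol OCCO
Why: Acid-catalysed acetalisation masks the aldehyde as a dioxolane, and excess glycol removes the MOM group by transacetalisation; benzyl ethers and the hindered ester are inert.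

Step 13
Reactants: 8 bromo acid; 19 methyl 4,6-bis(benzyloxy)-2-(1,3-dioxolan-2-yl)-3-hydroxy-5-methylbenzoate
Product: 20 2-[4,6-bis(benzyloxy)-2-(1,3-dioxolan-2-yl)-3-(methoxycarbonyl)-5-methylphenoxy]-4-methoxy-3-(methoxymethoxy)-6-methylbenzoic acid
Conditions: CuI (0.3 eq), picolinic acid (0.6 eq), Cs2CO3 (3.5 eq), DMSO, 100 °C, Ar; cold aq. citric acid to pH 4
Reagents that add atoms: none
Why: Ullmann diaryl ether condensation, helped by the ortho-carboxylate that delivers copper to the C–Br bond, with an electron-rich phenoxide whose aldehyde is masked.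

Step 14
Reactants: 20 diaryl ether acid
Product: 21 2-[2-(1,3-dioxolan-2-yl)-4,6-dihydroxy-3-(methoxycarbonyl)-5-methylphenoxy]-4-methoxy-3-(methoxymethoxy)-6-methylbenzoic acid
Conditions: H2 (1 atm), 10% Pd/C, EtOAc, rt
Reagents that add atoms: none
Why: Hydrogenolysis cleaves the two benzyl ethers under neutral conditions; the MOM ether, the hindered dioxolane and the diaryl ether are not reduced.

Step 15
Reactants: 21 seco acid
Product: 22 methyl 6-(1,3-dioxolan-2-yl)-8-hydroxy-3-methoxy-4-(methoxymethoxy)-1,9-dimethyl-11-oxo-11H-dibenzo[b,e][1,4]dioxepine-7-carboxylate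
Conditions: DCC (1.5 eq), DMAP (0.1 eq), CH2Cl2 (0.005 M), 0 °C → rt
Reagents that add atoms: none
Why: Steglich-type lactonisation closes the seven-membered depsidone ring onto the only reachable phenol (ortho to the ether oxygen); the other phenol is chelated to its ester and para to the ether link.

Step 16
Reactants: 22 depsidone
Product: 24 racemic lactol (rac-1,4,11-trihydroxy-10-methoxy-5,8-dimethyl-1H-isobenzofuro[4,5-b][1,4]benzodioxepine-3,7-dione), via formyl ester 23 (not isolated)
Conditions: 3 M aq. HCl/THF (1:3), 50 °C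
Reagents that add atoms: water O
Why: Acid hydrolysis removes dioxolane and MOM, and the aldehyde hydrate lactonises onto the neighbouring methyl ester (neighbouring-group participation) to give the 3-hydroxyphthalide; the hindered depsidone ester survives acid.

Step 17
Reactants: 24 racemic lactol
Product: 25 (1R)-4,11-dihydroxy-10-methoxy-5,8-dimethyl-3,7-dioxo-1H-isobenzofuro[4,5-b][1,4]benzodioxepin-1-yl acetate
Conditions: lipase (immobilised Burkholderia cepacia lipase, EC 3.1.1.3), vinyl acetate (5 eq), Et3N (0.1 eq), 2-MeTHF/toluene, 35 °C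
Reagents that add atoms: vinyl acetate C=COC(C)=O
Why: Lipase-catalysed dynamic kinetic resolution; the lactol racemises by base-catalysed ring–chain tautomerism while the enzyme acetylates only the R hemiacetal, giving the configurationally locked (R)-acylal, and the hindered or chelated phenols are not acylated.

Step 18
Reactants: 25 (R)-acetate
Product: 26 target, (1R)-1,4,11-trihydroxy-10-methoxy-5,8-dimethyl-1H-isobenzofuro[4,5-b][1,4]benzodioxepine-3,7-dione
Conditions: same immobilised lipase, n-BuOH (5 eq), dry MTBE/2-MeTHF, 20 °C, no base; filter, evaporate below 20 °C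
Reagents that add atoms: none
Why: Lipase-catalysed alcoholysis breaks the acyl C–O bond, so the acetal carbon keeps its R configuration; the enzyme's R preference leaves any S acetate behind, and base-free anhydrous conditions suppress ring opening.

**Compound list**
1 | creosol (2-methoxy-4-methylphenol) | COc1cc(C)ccc1O | starting material
2 | 2-methoxy-4-methylphenyl acetate | COc1cc(C)ccc1OC(C)=O | intermediate
3 | 5-[chloro(methoxy)methyl]-2-methoxy-4-methylphenyl acetate | COc1cc(C)c(C(Cl)OC)cc1OC(C)=O | intermediate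
4 | 5-formyl-2-methoxy-4-methylphenyl acetate | COc1cc(C)c(C=O)cc1OC(C)=O | intermediate
5 | 5-hydroxy-4-methoxy-2-methylbenzaldehyde | COc1cc(C)c(C=O)cc1O | intermediate
6 | 2-bromo-3-hydroxy-4-methoxy-6-methylbenzaldehyde | COc1cc(C)c(C=O)c(Br)c1O | intermediate
7 | 2-bromo-4-methoxy-3-(methoxymethoxy)-6-methylbenzaldehyde | COc1cc(C)c(C=O)c(Br)c1OCOC | intermediate
8 | 2-bromo-4-methoxy-3-(methoxymethoxy)-6-methylbenzoic acid | COc1cc(C)c(C(=O)O)c(Br)c1OCOC | intermediate
9 | methyl 2,4-dihydroxy-3-methylbenzoate | COC(=O)c1ccc(O)c(C)c1O | starting material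
10 | methyl 5-[chloro(methoxy)methyl]-2,4-dihydroxy-3-methylbenzoate | COC(=O)c1cc(C(Cl)OC)c(O)c(C)c1O | intermediate
11 | methyl 5-formyl-2,4-dihydroxy-3-methylbenzoate | COC(=O)c1cc(C=O)c(O)c(C)c1O | intermediate
12 | methyl 2,4-bis(benzyloxy)-5-formyl-3-methylbenzoate | COC(=O)c1cc(C=O)c(OCc2ccccc2)c(C)c1OCc1ccccc1 | intermediate
13 | methyl 2,4-bis(benzyloxy)-5-(formyloxy)-3-methylbenzoate | COC(=O)c1cc(OC=O)c(OCc2ccccc2)c(C)c1OCc1ccccc1 | intermediate
14 | methyl 2,4-bis(benzyloxy)-5-hydroxy-3-methylbenzoate | COC(=O)c1cc(O)c(OCc2ccccc2)c(C)c1OCc1ccccc1 | intermediate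
15 | methyl 2,4-bis(benzyloxy)-5-(methoxymethoxy)-3-methylbenzoate | COCOc1cc(C(=O)OC)c(OCc2ccccc2)c(C)c1OCc1ccccc1 | intermediate
16 | [3,5-bis(benzyloxy)-2-(methoxycarbonyl)-6-(methoxymethoxy)-4-methylphenyl]magnesium chloride | COCOc1c([Mg]Cl)c(C(=O)OC)c(OCc2ccccc2)c(C)c1OCc1ccccc1 | intermediate
17 | methyl 4,6-bis(benzyloxy)-2-formyl-3-(methoxymethoxy)-5-methylbenzoate | COCOc1c(C=O)c(C(=O)OC)c(OCc2ccccc2)c(C)c1OCc1ccccc1 | intermediate
18 | methyl 4,6-bis(benzyloxy)-2-(1,3-dioxolan-2-yl)-3-(methoxymethoxy)-5-methylbenzoate | COCOc1c(C2OCCO2)c(C(=O)OC)c(OCc2ccccc2)c(C)c1OCc1ccccc1 | intermediate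
19 | methyl 4,6-bis(benzyloxy)-2-(1,3-dioxolan-2-yl)-3-hydroxy-5-methylbenzoate | COC(=O)c1c(C2OCCO2)c(O)c(OCc2ccccc2)c(C)c1OCc1ccccc1 | intermediate
20 | 2-[4,6-bis(benzyloxy)-2-(1,3-dioxolan-2-yl)-3-(methoxycarbonyl)-5-methylphenoxy]-4-methoxy-3-(methoxymethoxy)-6-methylbenzoic acid | COCOc1c(OC)cc(C)c(C(=O)O)c1Oc1c(C2OCCO2)c(C(=O)OC)c(OCc2ccccc2)c(C)c1OCc1ccccc1 | intermediate
21 | 2-[2-(1,3-dioxolan-2-yl)-4,6-dihydroxy-3-(methoxycarbonyl)-5-methylphenoxy]-4-methoxy-3-(methoxymethoxy)-6-methylbenzoic acid | COCOc1c(OC)cc(C)c(C(=O)O)c1Oc1c(C2OCCO2)c(C(=O)OC)c(O)c(C)c1O | intermediate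
22 | methyl 6-(1,3-dioxolan-2-yl)-8-hydroxy-3-methoxy-4-(methoxymethoxy)-1,9-dimethyl-11-oxo-11H-dibenzo[b,e][1,4]dioxepine-7-carboxylate | COCOc1c(OC)cc(C)c2c1Oc1c(C3OCCO3)c(C(=O)OC)c(O)c(C)c1OC2=O | intermediate
23 | methyl 6-formyl-4,8-dihydroxy-3-methoxy-1,9-dimethyl-11-oxo-11H-dibenzo[b,e][1,4]dioxepine-7-carboxylate | COc1cc(C)c2c(c1O)Oc1c(C=O)c(C(=O)OC)c(O)c(C)c1OC2=O | intermediate
24 | rac-1,4,11-trihydroxy-10-methoxy-5,8-dimethyl-1H-isobenzofuro[4,5-b][1,4]benzodioxepine-3,7-dione (depsidone with a 3-hydroxyphthalide fused to the B ring, racemic at the lactol carbon) | COc1cc(C)c2c(c1O)Oc1c(c(C)c(O)c3c1C(O)OC3=O)OC2=O | intermediate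
25 | (1R)-4,11-dihydroxy-10-methoxy-5,8-dimethyl-3,7-dioxo-1H-isobenzofuro[4,5-b][1,4]benzodioxepin-1-yl acetate | COc1cc(C)c2c(c1O)Oc1c(c(C)c(O)c3c1[C@H](OC(C)=O)OC3=O)OC2=O | intermediate
26 | (1R)-1,4,11-trihydroxy-10-methoxy-5,8-dimethyl-1H-isobenzofuro[4,5-b][1,4]benzodioxepine-3,7-dione (CNP0211607.1; the 11-hydroxy analogue of stictic acid, R at the lactol carbon) | COc1cc(C)c2c(c1O)Oc1c(c(C)c(O)c3c1[C@H](O)OC3=O)OC2=O | target

**Totals**
Total step count: 18. Longest linear sequence: 12 steps (steps 1–6 or 7–12, then 13–18).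

**Three steps most likely to fail**

Step 13, the Ullmann coupling that forms a tetra-ortho-substituted diaryl ether. Fallback: invert the order of ether formation and formylation. It sets out from 14, which has one free ortho position, and couples it with 8 under the same copper catalysis to give 2-[2,4-bis(benzyloxy)-5-(methoxycarbonyl)-3-methylphenoxy]-4-methoxy-3-(methoxymethoxy)-6-methylbenzoic acid F1. Directed magnesiation between ester and aryloxy group (TMPMgCl·LiCl, 2.6 eq, THF, 0 °C; the first equivalent forms the carboxylate) and DMF quench then give 2-[4,6-bis(benzyloxy)-2-formyl-3-(methoxycarbonyl)-5-methylphenoxy]-4-methoxy-3-(methoxymethoxy)-6-methylbenzoic acid F2. Acetalisation under MOM-sparing conditions (1,2-bis(trimethylsilyloxy)ethane, cat. TMSOTf, CH2Cl2, −78 °C) comes back to the route at 20.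

Step 17, the lipase DKR: the lactol is hindered, and both the rate and the R sense have to be found by screening. Fallback: set the stereocentre with a small-molecule acyl-transfer catalyst instead. It sets out from 24, which is treated with Ac2O (4 eq), iPr2NEt and a chiral isothiourea (10 mol %, the enantiomer that gives the R acylal) in CH2Cl2 at 0 °C. This is an acylative dynamic kinetic resolution; the phenols are acetylated as well, giving (1R)-10-methoxy-5,8-dimethyl-3,7-dioxo-1H-isobenzofuro[4,5-b][1,4]benzodioxepine-1,4,11-triyl triacetate F3. The lipase/n-BuOH conditions of step 18 then remove all three acetates, and the fallback comes back to the route at 26.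

Step 18, the enzymatic deacetylation: it may be slow or erode the enantiomeric excess. Fallback: use a carbonate that is removed without enzyme or protic nucleophile. It sets out from 24, which under the lipase DKR with allyl vinyl carbonate in place of vinyl acetate gives allyl (1S)-4,11-dihydroxy-10-methoxy-5,8-dimethyl-3,7-dioxo-1H-isobenzofuro[4,5-b][1,4]benzodioxepin-1-yl carbonate F4. The descriptor changes by CIP priority only; the spatial arrangement is that of 26. Pd(PPh3)4 (2 mol %) and PhSiH3 in CH2Cl2 at 0 °C then remove the allyloxycarbonyl group under neutral aprotic conditions, and the fallback comes back to the route at 26.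

**Further compounds**
F1 | step 13 | 2-[2,4-bis(benzyloxy)-5-(methoxycarbonyl)-3-methylphenoxy]-4-methoxy-3-(methoxymethoxy)-6-methylbenzoic acid | COCOc1c(OC)cc(C)c(C(=O)O)c1Oc1cc(C(=O)OC)c(OCc2ccccc2)c(C)c1OCc1ccccc1
F2 | step 13 | 2-[4,6-bis(benzyloxy)-2-formyl-3-(methoxycarbonyl)-5-methylphenoxy]-4-methoxy-3-(methoxymethoxy)-6-methylbenzoic acid | COCOc1c(OC)cc(C)c(C(=O)O)c1Oc1c(C=O)c(C(=O)OC)c(OCc2ccccc2)c(C)c1OCc1ccccc1
F3 | step 17 | (1R)-10-methoxy-5,8-dimethyl-3,7-dioxo-1H-isobenzofuro[4,5-b][1,4]benzodioxepine-1,4,11-triyl triacetate | COc1cc(C)c2c(c1OC(C)=O)Oc1c(c(C)c(OC(C)=O)c3c1[C@H](OC(C)=O)OC3=O)OC2=O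
F4 | step 18 | allyl (1S)-4,11-dihydroxy-10-methoxy-5,8-dimethyl-3,7-dioxo-1H-isobenzofuro[4,5-b][1,4]benzodioxepin-1-yl carbonate | COc1cc(C)c2c(c1O)Oc1c(c(C)c(O)c3c1[C@H](OC(=O)OCC=C)OC3=O)OC2=O
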